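## Retrosynthetic overview
1. Key disconnection: the quinonyl‑CH2–CH= bond (C1'–C2'), not the usual ring‑C3–allyl bond. The target comes from free chloromethylquinone 6 and an (E)-vinylalane made in situ from C28 enyne 13. Syn‑methylalumination creates the Δ2' E‑olefin and its methyl, and Ni(0) joins the fragments with no hydroquinone protection or re‑oxidation.
2. Enyne 13 comes from geranylgeraniol 7 by one C5 iteration of the same carboalumination (alkyne to E‑allylic alcohol) and two propargylations with 1,3‑dilithiopropyne.
3. Quinone 6 comes from chloromethylation of 2,8‑dimethyl‑1,4‑naphthoquinone 5 at its only quinonoid C–H.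
4. Quinone 5 comes from a bromine‑directed Diels–Alder reaction of 2‑bromo‑6‑methylbenzoquinone 2 with (E)-piperylene 3. This step fixes the 2‑Me/8‑Me relationship rather than 2‑Me/5‑Me.
5. Ring order: the quinone ring first (carbocycle of phenol 1, oxidised), the benzo ring second (Diels–Alder, then aromatisation). No ring is formed after the chain is attached.

Assumption: the target has no stereocentre, so "single enantiomer" is read as the single all‑E geometric isomer with five defined E trisubstituted alkenes. Menaquinone numbering is used throughout (C2‑Me, C3‑side chain, C8‑Me), which corresponds to IUPAC 2‑hexaprenyl‑3,5‑dimethyl.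

## Route

**Step 1**
Reactants: 1, 2‑bromo‑6‑methylphenol
Product: 2, 2‑bromo‑6‑methyl‑1,4‑benzoquinone
Conditions: (KSO3)2NO (2.5 equiv), KH2PO4 buffer, H2O/acetone, 0 °C → rt
Reagents that add atoms: Fremy's salt, [K+].[K+].[O]N(S(=O)(=O)[O-])S(=O)(=O)[O-] (supplies the C4 oxygen)
Why: In this Teuber oxidation the phenoxyl radical is trapped at the only free para position by a second nitroxide radical and collapses to the p‑quinone, leaving Br and CH3 untouched.

**Step 2**
Reactants: 2, 2‑bromo‑6‑methyl‑1,4‑benzoquinone; 3, (E)-penta‑1,3‑diene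
Product: 4, (±)-2,8‑dimethyl‑5,8‑dihydronaphthalene‑1,4‑dione
Conditions: 3 (3 equiv), PhMe, sealed tube, 45 °C, dark; then Et3N (1.2 equiv), 0 °C → rt
Reagents that add atoms: (E)-penta‑1,3‑diene (3), C/C=C/C=C
Why: This haloquinone Diels–Alder reaction occurs at the more electron‑poor C2(Br)=C3 bond, where Br and CH3 both donate into C4=O so that C1=O controls polarisation, the diene CH2 terminus bonds to C3‑H and the CHMe terminus to C2‑Br ("ortho" rule), the new methyl lands peri to the carbonyl that carries the neighbouring quinone methyl, and Et3N then removes HBr (the C8 stereocentre is transient).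

**Step 3**
Reactants: 4, (±)-2,8‑dimethyl‑5,8‑dihydronaphthalene‑1,4‑dione (crude; any naphthalene‑1,4‑diol tautomer converges)
Product: 5, 2,8‑dimethyl‑1,4‑naphthoquinone
Conditions: DDQ (1.1 equiv), benzene, rt → 60 °C; recrystallise to remove any 2,5‑isomer
Reagents that add atoms: none
Why: DDQ dehydrogenation (aromatisation) is driven by formation of the benzo ring, and both the dihydroquinone and its hydroquinone tautomer lose 2 H to give the same quinone.

**Step 4**
Reactants: 5, 2,8‑dimethyl‑1,4‑naphthoquinone
Product: 6, 3‑(chloromethyl)-2,8‑dimethyl‑1,4‑naphthoquinone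
Conditions: 37 % aq HCHO, HCl (g), AcOH, rt
Reagents that add atoms: formaldehyde, C=O; hydrogen chloride, Cl
Why: This Blanc‑type chloromethylation, as practised on menadione, can only occur at C3‑H because it is the sole quinonoid C–H and the benzo ring is deactivated by two carbonyls.

**Step 5**
Reactants: 7, (2E,6E,10E)-geranylgeraniol
Product: 8, (2E,6E,10E)-geranylgeranyl bromide
Conditions: PBr3 (0.4 equiv), Et2O, −10 → 0 °C; used crude
Reagents that add atoms: phosphorus tribromide, BrP(Br)Br
Why: SN2 displacement of the primary allylic phosphite ester at or below 0 °C proceeds without allylic transposition or E/Z erosion.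

**Step 6**
Reactants: 8, geranylgeranyl bromide; 9, propyne
Product: 10, (5E,9E,13E)-6,10,14,18‑tetramethylnonadeca‑5,9,13,17‑tetraen‑1‑yne
Conditions: 9 (2 equiv), n‑BuLi (4 equiv), TMEDA, Et2O/hexane, −78 → 0 °C; then 8, −78 °C → rt; aq NH4Cl
Reagents that add atoms: propyne (9, used as 1,3‑dilithiopropyne), CC#C
Why: In this dianion propargylation the more basic sp3 carbanion of LiCH2C≡CLi attacks the primary allylic bromide by SN2 (α‑attack, olefin untouched), and the acetylide is simply protonated on work‑up.

**Step 7**
Reactants: 10, C23 enyne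
Product: 11, (2E,6E,10E,14E)-geranylfarnesol (3,7,11,15,19‑pentamethylicosa‑2,6,10,14,18‑pentaen‑1‑ol)
Conditions: Me3Al (2.5 equiv), Cp2ZrCl2 (0.25 equiv), ClCH2CH2Cl, 0 °C → rt; strip volatiles; n‑BuLi, hexane/THF, 0 °C; (CH2O)n, rt
Reagents that add atoms: trimethylaluminium, C[Al](C)C (CH3); paraformaldehyde, C=O (CH2O)
Why: Negishi Zr‑catalysed syn‑methylalumination puts Me on the internal and Al on the terminal alkyne carbon, and the derived alanate adds to formaldehyde with retention, so the new trisubstituted alkene is E while the isolated trisubstituted alkenes stay inert.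

**Step 8**
Reactants: 11, geranylfarnesol
Product: 12, (2E,6E,10E,14E)-geranylfarnesyl bromide
Conditions: PBr3 (0.4 equiv), Et2O, −10 → 0 °C; used crude
Reagents that add atoms: phosphorus tribromide, BrP(Br)Br
Why: This is the same SN2 bromination of a primary allylic alcohol as step 5, and the geometry is retained.

**Step 9**
Reactants: 12, geranylfarnesyl bromide; 9, propyne
Product: 13, (5E,9E,13E,17E)-6,10,14,18,22‑pentamethyltricosa‑5,9,13,17,21‑pentaen‑1‑yne
Conditions: 9 (2 equiv), n‑BuLi (4 equiv), TMEDA, Et2O/hexane, −78 → 0 °C; then 12, −78 °C → rt; aq NH4Cl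
Reagents that add atoms: propyne (9, used as 1,3‑dilithiopropyne), CC#C
Why: This is the same dianion propargylation (SN2 at the primary allylic carbon) as step 6.

**Step 10 (key step)**
Reactants: 13, C28 enyne; 6, 3‑(chloromethyl)-2,8‑dimethyl‑1,4‑naphthoquinone
Product: 14, target, 2,8‑dimethyl‑3‑[(2E,6E,10E,14E,18E)-3,7,11,15,19,23‑hexamethyltetracosa‑2,6,10,14,18,22‑hexaenyl]-1,4‑naphthoquinone
Conditions: 13, Me3Al (1.5 equiv), Cp2ZrCl2 (0.25 equiv), ClCH2CH2Cl, rt; remove all volatiles and excess Me3Al in vacuo, triturate with hexane; then 6 (1.0 equiv), NiCl2(PPh3)2 (3 mol %)/n‑BuLi (6 mol %), THF, −20 °C → rt, dark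
Reagents that add atoms: trimethylaluminium, C[Al](C)C (CH3 at C3')
Why: Negishi syn‑carboalumination followed by Ni(0)‑catalysed sp2–sp3 cross‑coupling works because oxidative addition into the activated quinonyl‑CH2–Cl bond is faster than any attack on the quinone once free Me3Al is removed, and the vinyl group transfers with retention, so the last E alkene, its methyl and the C1'–C2' bond are set in one operation at the quinone oxidation level.

## Compound list
1 | 2‑bromo‑6‑methylphenol | Cc1cccc(Br)c1O | starting material
2 | 2‑bromo‑6‑methyl‑1,4‑benzoquinone | CC1=CC(=O)C=C(Br)C1=O | intermediate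
3 | (E)-penta‑1,3‑diene | C/C=C/C=C | starting material
4 | (±)-2,8‑dimethyl‑5,8‑dihydronaphthalene‑1,4‑dione | CC1=CC(=O)C2=C(C(C)C=CC2)C1=O | intermediate
5 | 2,8‑dimethyl‑1,4‑naphthoquinone | CC1=CC(=O)c2cccc(C)c2C1=O | intermediate
6 | 3‑(chloromethyl)-2,8‑dimethyl‑1,4‑naphthoquinone | CC1=C(CCl)C(=O)c2cccc(C)c2C1=O | intermediate
7 | (2E,6E,10E)-geranylgeraniol | CC(C)=CCC/C(C)=C/CC/C(C)=C/CC/C(C)=C/CO | starting material
8 | (2E,6E,10E)-geranylgeranyl bromide | CC(C)=CCC/C(C)=C/CC/C(C)=C/CC/C(C)=C/CBr | intermediate
9 | propyne | CC#C | starting material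
10 | (5E,9E,13E)-6,10,14,18‑tetramethylnonadeca‑5,9,13,17‑tetraen‑1‑yne | CC(C)=CCC/C(C)=C/CC/C(C)=C/CC/C(C)=C/CCC#C | intermediate
11 | (2E,6E,10E,14E)-geranylfarnesol | CC(C)=CCC/C(C)=C/CC/C(C)=C/CC/C(C)=C/CC/C(C)=C/CO | intermediate
12 | (2E,6E,10E,14E)-geranylfarnesyl bromide | CC(C)=CCC/C(C)=C/CC/C(C)=C/CC/C(C)=C/CC/C(C)=C/CBr | intermediate
13 | (5E,9E,13E,17E)-6,10,14,18,22‑pentamethyltricosa‑5,9,13,17,21‑pentaen‑1‑yne | CC(C)=CCC/C(C)=C/CC/C(C)=C/CC/C(C)=C/CC/C(C)=C/CCC#C | intermediate
14 | 8‑methylmenaquinone‑6 (C42H58O2) | CC(C)=CCC/C(C)=C/CC/C(C)=C/CC/C(C)=C/CC/C(C)=C/CC/C(C)=C/CC1=C(C)C(=O)c2c(C)cccc2C1=O | target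

## Summary
Total steps: 10.
Longest linear sequence: 6 (7 → 8 → 10 → 11 → 12 → 13 → 14). The quinone branch is 4 steps plus the coupling.

Steps most likely to fail:
1. **Step 10.**
   - Risk: residual Me3Al or the alane may add to or reduce the free quinone, and 3–5 % of the regioisomeric carboalumination product is hard to remove.
   - Fallback (reverse the polarity and mask the quinone): quench the alane with I2 to give the (E)-vinyl iodide. Run a Pd‑catalysed Negishi coupling with the benzylic zinc reagent of 3‑(chloromethyl)-1,4‑dimethoxy‑2,8‑dimethylnaphthalene, which is made from 5 by Na2S2O4 reduction, Me2SO4 methylation and chloromethylation. Finish with CAN oxidation.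
2. **Step 2.**
   - Risk: piperylene is only weakly polarised, so some 2,5‑dimethyl isomer may form.
   - Fallback: use the strongly polarised 1‑(trimethylsilyloxy)buta‑1,3‑diene with 2 to obtain 8‑hydroxy‑2‑methyl‑1,4‑naphthoquinone regiospecifically. Convert it to the triflate, then carry out Pd‑catalysed methylation with trimethylboroxine to reach 5.
3. **Steps 6 and 9.**
   - Risk: the polyprenyl bromides are labile, and SN2', allene or dialkylation by‑products are possible.
   - Fallback (avoid allylic halides altogether): carboaluminate 10 and quench with I2 to give the (E)-vinyl iodide. Couple it under Pd(0) with 4‑(trimethylsilyl)but‑3‑ynylzinc bromide, then desilylate with K2CO3/MeOH to give 13. The step count is the same as steps 7–9.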